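**Retrosynthetic overview**
1. Target 23 ⇐ bis-silyl ether 22 (desilylation). Ring C of 22 is closed last by a 1,2-aryl shift: alcohol 19 → triflate → phenonium ion → ipso Friedel–Crafts capture by silyl-marked ring A, which sets C3 by inversion.
2. 19 ⇐ 16 (directed lithiation/silylation) ⇐ aryl Grignard of bromide 14 (rings B/D) + (R)-glycidyl ether 7 (ring A plus the C3 unit).
3. 7 ⇐ phenol 5 + (S)-glycidol; 5 ⇐ resorcinol by mono-methylation, silylation and C–H borylation/oxidation.
4. 14 ⇐ cyclohexane-1,3-dione + 3-methylbut-2-enal: ring D by Knoevenagel/oxa-6π, then aromatisation to ring B and bromination.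
5. Ring order: D, then B (by aromatisation); ring A is bought as resorcinol; ring C last.

Assumption: the drawn target is the 3R enantiomer, and (S)-glycidol of high ee is a catalogue chemical and the only source of chirality.

**Step 1**
Reactants: 1 resorcinol
Product: 2 3-methoxyphenol
Conditions: MeI (1.0 equiv), K2CO3, acetone, reflux; unreacted 1 recycled
Reagents that add atoms: iodomethane, CI
Why: Williamson ether synthesis; statistical mono-methylation of a symmetric diphenol, with the mono ether separated from 1 and the dimethyl ether.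

**Step 2**
Reactants: 2 3-methoxyphenol
Product: 3 triisopropyl(3-methoxyphenoxy)silane
Conditions: TIPSCl, imidazole, DMF, rt
Reagents that add atoms: chlorotriisopropylsilane, CC(C)[Si](Cl)(C(C)C)C(C)C
Why: Standard phenol silylation; the bulky silyl ether survives all later basic and organometallic steps.

**Step 3**
Reactants: 3 triisopropyl(3-methoxyphenoxy)silane
Product: 5 3-methoxy-5-[(triisopropylsilyl)oxy]phenol, via aryl pinacol boronate 4 (not isolated)
Conditions: [Ir(OMe)(cod)]2 (1 mol %), dtbpy (2 mol %), B2pin2 (0.6 equiv), THF, 80 °C; then Oxone (2KHSO5·KHSO4·K2SO4), acetone/H2O, rt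
Reagents that add atoms: potassium peroxymonosulfate, [K+].[O-]S(=O)(=O)OO
Why: Sterically controlled iridium-catalysed C–H borylation goes to C5, the only C–H with no ortho substituent, and one-pot oxidation of the C–B bond gives the phenol.

**Step 4**
Reactants: 5 3-methoxy-5-[(triisopropylsilyl)oxy]phenol, 6 (S)-glycidol
Product: 7 (R)-triisopropyl{3-methoxy-5-[(oxiran-2-yl)methoxy]phenoxy}silane
Conditions: PPh3, DIAD, THF, 0 °C → rt
Reagents that add atoms: none
Why: Mitsunobu etherification at the primary carbon of glycidol; the stereocentre is not touched (S becomes R only through the change in CIP priorities).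

**Step 5**
Reactants: 8 cyclohexane-1,3-dione, 9 3-methylbut-2-enal
Product: 11 2,2-dimethyl-7,8-dihydro-2H-chromen-5(6H)-one, via alkylidene dione 10 (not isolated)
Conditions: ethylenediammonium diacetate (10 mol %), MeOH, rt → 50 °C
Reagents that add atoms: none
Why: Knoevenagel condensation then oxa-6π electrocyclisation (formal [3+3] annulation) builds ring D; regiochemistry is unambiguous because the dione is symmetric.

**Step 6**
Reactants: 11 2,2-dimethyl-7,8-dihydro-2H-chromen-5(6H)-one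
Product: 13 triisopropyl[(2,2-dimethyl-2H-chromen-5-yl)oxy]silane, via silyl dienol ether 12 (not isolated)
Conditions: LiN(i-Pr)2, THF, −78 °C; TIPSOTf, −78 → 0 °C; then DDQ, 0 °C → rt
Reagents that add atoms: triisopropylsilyl trifluoromethanesulfonate, CC(C)[Si](C(C)C)(C(C)C)OS(=O)(=O)C(F)(F)F
Why: Kinetic enolisation at C6 and O-silylation give the cross-conjugated dienol ether, which DDQ dehydrogenates to the aryl silyl ether (aromatisation-driven hydride abstraction), so ring B arrives already protected.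

**Step 7**
Reactants: 13 triisopropyl[(2,2-dimethyl-2H-chromen-5-yl)oxy]silane
Product: 14 [(8-bromo-2,2-dimethyl-2H-chromen-5-yl)oxy]triisopropylsilane
Conditions: NBS (1.0 equiv), DMF, −20 °C, dark
Reagents that add atoms: N-bromosuccinimide, O=C1CCC(=O)N1Br
Why: Electrophilic aromatic bromination; C8 is para to the silyloxy group and ortho to the ring oxygen, whereas C6 is shielded by the silyl group that the peri C4–H pushes toward it.

**Step 8**
Reactants: 14 [(8-bromo-2,2-dimethyl-2H-chromen-5-yl)oxy]triisopropylsilane, 7 (R)-triisopropyl{3-methoxy-5-[(oxiran-2-yl)methoxy]phenoxy}silane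
Product: 16 (R)-1-{2,2-dimethyl-5-[(triisopropylsilyl)oxy]-2H-chromen-8-yl}-3-{3-methoxy-5-[(triisopropylsilyl)oxy]phenoxy}propan-2-ol, via arylmagnesium bromide 15 (not isolated)
Conditions: Mg, LiCl, THF, rt; then CuI (10 mol %), 7, −30 → 0 °C; aqueous work-up
Reagents that add atoms: none
Why: Magnesium insertion then copper-catalysed SN2 opening of the epoxide at its terminal CH2 by the aryl Grignard reagent; the stereocentre is a spectator, so R is retained.

**Step 9**
Reactants: 16 (R)-1-{2,2-dimethyl-5-[(triisopropylsilyl)oxy]-2H-chromen-8-yl}-3-{3-methoxy-5-[(triisopropylsilyl)oxy]phenoxy}propan-2-ol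
Product: 19 (R)-1-{2,2-dimethyl-5-[(triisopropylsilyl)oxy]-2H-chromen-8-yl}-3-{3-methoxy-5-[(triisopropylsilyl)oxy]-2-(trimethylsilyl)phenoxy}propan-2-ol, via dilithio species 17 (not isolated), via bis-silylated ether 18 (not isolated)
Conditions: n-BuLi (2.2 equiv), THF, −78 → 0 °C; Me3SiCl, −78 °C; then K2CO3, MeOH, 0 °C
Reagents that add atoms: chlorotrimethylsilane, C[Si](C)(C)Cl
Why: Directed ortho-metalation: after O-lithiation, the ring A C–H flanked by OMe and the alkoxide-bearing OCH2 group is the only doubly coordinated site, so it is lithiated and silylated; methanolysis removes the O-silyl group, and the C–Si bond marks the carbon that must become C4a.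

**Step 10**
Reactants: 19 (R)-1-{2,2-dimethyl-5-[(triisopropylsilyl)oxy]-2H-chromen-8-yl}-3-{3-methoxy-5-[(triisopropylsilyl)oxy]-2-(trimethylsilyl)phenoxy}propan-2-ol
Product: 22 (R)-3-{2,2-dimethyl-5-[(triisopropylsilyl)oxy]-2H-chromen-8-yl}-5-methoxy-7-[(triisopropylsilyl)oxy]chromane, via secondary triflate 20 (not isolated), via spiro phenonium triflate 21 (not isolated)
Conditions: Tf2O (1.1 equiv), 2,6-di-tert-butyl-4-methylpyridine (2.5 equiv), CH2Cl2, −78 → 0 °C
Reagents that add atoms: none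
Why: Proposed new method: triflation lets the electron-rich ring B (ortho ring oxygen, para silyloxy) displace triflate from the back (Ar1-3 participation) to give phenonium ion 21 with inversion at the future C3; ring A then opens the cyclopropane at its CH2 carbon through a six-membered transition state (Ar2-6, preferred over five-ring attack at the substituted carbon, as in the 6-endo cyclisation of aryl glycidyl ethers to chroman-3-ols), attacking ipso to silicon so that C4–C4a forms only between O1 and OMe, and loss of the silyl cation rearomatises; the net stereospecific 1,2-aryl shift closes ring C and sets C3 as R; the closest known reactions are solvolytic phenonium 1,2-aryl migrations of β-aryl sulfonates and the epoxide–arene cyclisation of aryl glycidyl ethers, neither shown with a tethered arylsilane as the terminating nucleophile.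

**Step 11**
Reactants: 22 (R)-3-{2,2-dimethyl-5-[(triisopropylsilyl)oxy]-2H-chromen-8-yl}-5-methoxy-7-[(triisopropylsilyl)oxy]chromane
Product: 23 (R)-3-(5-hydroxy-2,2-dimethyl-2H-chromen-8-yl)-5-methoxychroman-7-ol
Conditions: Bu4NF (2.2 equiv), AcOH (2.2 equiv), THF, 0 °C
Reagents that add atoms: none
Why: Fluoride cleavage of both aryl silyl ethers, buffered with acetic acid so the chromene and the electron-rich phenols see no strong base; C3 is untouched.

**Compound list**
1 | resorcinol | Oc1cccc(O)c1 | starting material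
2 | 3-methoxyphenol | COc1cccc(O)c1 | intermediate
3 | triisopropyl(3-methoxyphenoxy)silane | COc1cccc(O[Si](C(C)C)(C(C)C)C(C)C)c1 | intermediate
4 | 2-{3-methoxy-5-[(triisopropylsilyl)oxy]phenyl}-4,4,5,5-tetramethyl-1,3,2-dioxaborolane | COc1cc(O[Si](C(C)C)(C(C)C)C(C)C)cc(B2OC(C)(C)C(C)(C)O2)c1 | intermediate (not isolated)
5 | 3-methoxy-5-[(triisopropylsilyl)oxy]phenol | COc1cc(O)cc(O[Si](C(C)C)(C(C)C)C(C)C)c1 | intermediate
6 | (S)-glycidol, (S)-oxiran-2-ylmethanol | OC[C@H]1CO1 | starting material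
7 | (R)-triisopropyl{3-methoxy-5-[(oxiran-2-yl)methoxy]phenoxy}silane | COc1cc(OC[C@H]2CO2)cc(O[Si](C(C)C)(C(C)C)C(C)C)c1 | intermediate
8 | cyclohexane-1,3-dione | O=C1CCCC(=O)C1 | starting material
9 | 3-methylbut-2-enal | CC(C)=CC=O | starting material
10 | 2-(3-methylbut-2-en-1-ylidene)cyclohexane-1,3-dione | CC(C)=CC=C1C(=O)CCCC1=O | intermediate (not isolated)
11 | 2,2-dimethyl-7,8-dihydro-2H-chromen-5(6H)-one | CC1(C)C=CC2=C(O1)CCCC2=O | intermediate
12 | triisopropyl[(2,2-dimethyl-7,8-dihydro-2H-chromen-5-yl)oxy]silane | CC1(C)C=CC2=C(O1)CCC=C2O[Si](C(C)C)(C(C)C)C(C)C | intermediate (not isolated)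
13 | triisopropyl[(2,2-dimethyl-2H-chromen-5-yl)oxy]silane | CC1(C)C=Cc2c(O[Si](C(C)C)(C(C)C)C(C)C)cccc2O1 | intermediate
14 | [(8-bromo-2,2-dimethyl-2H-chromen-5-yl)oxy]triisopropylsilane | CC1(C)C=Cc2c(O[Si](C(C)C)(C(C)C)C(C)C)ccc(Br)c2O1 | intermediate
15 | {2,2-dimethyl-5-[(triisopropylsilyl)oxy]-2H-chromen-8-yl}magnesium bromide | CC1(C)C=Cc2c(O[Si](C(C)C)(C(C)C)C(C)C)ccc([Mg]Br)c2O1 | intermediate (not isolated)
16 | (R)-1-{2,2-dimethyl-5-[(triisopropylsilyl)oxy]-2H-chromen-8-yl}-3-{3-methoxy-5-[(triisopropylsilyl)oxy]phenoxy}propan-2-ol | COc1cc(OC[C@H](O)Cc2ccc(O[Si](C(C)C)(C(C)C)C(C)C)c3C=CC(C)(C)Oc23)cc(O[Si](C(C)C)(C(C)C)C(C)C)c1 | intermediate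
17 | dilithio derivative of 16: lithium (R)-alkoxide, ring A lithiated at the carbon between OMe and OCH2 | COc1cc(O[Si](C(C)C)(C(C)C)C(C)C)cc(OC[C@H](O[Li])Cc2ccc(O[Si](C(C)C)(C(C)C)C(C)C)c3C=CC(C)(C)Oc23)c1[Li] | intermediate (not isolated)
18 | (R)-trimethylsilyl ether of 19 (C-silyl and O-silyl) | COc1cc(O[Si](C(C)C)(C(C)C)C(C)C)cc(OC[C@H](O[Si](C)(C)C)Cc2ccc(O[Si](C(C)C)(C(C)C)C(C)C)c3C=CC(C)(C)Oc23)c1[Si](C)(C)C | intermediate (not isolated)
19 | (R)-1-{2,2-dimethyl-5-[(triisopropylsilyl)oxy]-2H-chromen-8-yl}-3-{3-methoxy-5-[(triisopropylsilyl)oxy]-2-(trimethylsilyl)phenoxy}propan-2-ol | COc1cc(O[Si](C(C)C)(C(C)C)C(C)C)cc(OC[C@H](O)Cc2ccc(O[Si](C(C)C)(C(C)C)C(C)C)c3C=CC(C)(C)Oc23)c1[Si](C)(C)C | intermediate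
20 | (R)-trifluoromethanesulfonate of 19 | COc1cc(O[Si](C(C)C)(C(C)C)C(C)C)cc(OC[C@H](OS(=O)(=O)C(F)(F)F)Cc2ccc(O[Si](C(C)C)(C(C)C)C(C)C)c3C=CC(C)(C)Oc23)c1[Si](C)(C)C | intermediate (not isolated)
21 | spiro[2.5]octadienyl (phenonium) cation of ring B as its triflate; the cyclopropane CH is inverted relative to 20, the spiro carbon is not defined | COc1cc(O[Si](C(C)C)(C(C)C)C(C)C)cc(OC[C@@H]2CC23C=CC(O[Si](C(C)C)(C(C)C)C(C)C)=C4C=CC(C)(C)[O+]=C34)c1[Si](C)(C)C.[O-]S(=O)(=O)C(F)(F)F | intermediate (not isolated)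
22 | (R)-3-{2,2-dimethyl-5-[(triisopropylsilyl)oxy]-2H-chromen-8-yl}-5-methoxy-7-[(triisopropylsilyl)oxy]chromane | COc1cc(O[Si](C(C)C)(C(C)C)C(C)C)cc2c1C[C@H](c1ccc(O[Si](C(C)C)(C(C)C)C(C)C)c3c1OC(C)(C)C=C3)CO2 | intermediate
23 | (R)-3-(5-hydroxy-2,2-dimethyl-2H-chromen-8-yl)-5-methoxychroman-7-ol | COc1cc(O)cc2c1C[C@H](c1ccc(O)c3c1OC(C)(C)C=C3)CO2 | target

**Totals**
Total step count: 11. Longest linear sequence: 8 steps (1, 2, 3, 4, 8, 9, 10, 11) from resorcinol; the ring B/D branch (5, 6, 7) joins at step 8.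

**Three steps most likely to fail**

Step 10 (the proposed new step). Risks: the chromene ring oxygen could compete as a five-ring neighbouring group; the phenonium ion could lose its tertiary allylic or silyl group; five-ring closure or elimination could intervene. The fallback uses known isoflavone chemistry, sets out from 5 and 14 and returns at 22. Phenol 5 is protected with MOMCl/i-Pr2NEt as 1-methoxy-3-(methoxymethoxy)-5-[(triisopropylsilyl)oxy]benzene F1. Lithiation between the two alkoxy groups (n-BuLi, THF, 0 °C) and acylation with N-methoxy-N-methylacetamide give 1-{2-methoxy-6-(methoxymethoxy)-4-[(triisopropylsilyl)oxy]phenyl}ethanone F2. HCl in MeOH frees the chelated phenol, 1-{2-hydroxy-6-methoxy-4-[(triisopropylsilyl)oxy]phenyl}ethanone F3. DMF dimethyl acetal at 90 °C gives (E)-3-(dimethylamino)-1-{2-hydroxy-6-methoxy-4-[(triisopropylsilyl)oxy]phenyl}prop-2-en-1-one F4, and I2 closes it to 3-iodo-5-methoxy-7-[(triisopropylsilyl)oxy]-4H-chromen-4-one F5. Grignard reagent 15 (from 14) is quenched with 2-isopropoxy-4,4,5,5-tetramethyl-1,3,2-dioxaborolane to give 2-{2,2-dimethyl-5-[(triisopropylsilyl)oxy]-2H-chromen-8-yl}-4,4,5,5-tetramethyl-1,3,2-dioxaborolane F6. Suzuki coupling of F5 with F6 (Pd(PPh3)4, K3PO4, dioxane/H2O) gives the isoflavone 3-{2,2-dimethyl-5-[(triisopropylsilyl)oxy]-2H-chromen-8-yl}-5-methoxy-7-[(triisopropylsilyl)oxy]-4H-chromen-4-one F7. Asymmetric transfer hydrogenation with dynamic kinetic resolution (RuCl[(R,R)-TsDPEN](p-cymene), HCO2H/Et3N) reduces the C2=C3 bond and the ketone to cis (3R,4R)-3-{2,2-dimethyl-5-[(triisopropylsilyl)oxy]-2H-chromen-8-yl}-5-methoxy-7-[(triisopropylsilyl)oxy]chroman-4-ol F8. Ionic deoxygenation (Et3SiH, BF3·OEt2, CH2Cl2, −78 °C) through the ring A-stabilised benzylic cation then gives 22.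

Step 7. Risks: bromination at C6 instead of C8, or NBS attack on the chromene double bond. The fallback fixes the bromine before ring D exists, sets out from 1 and returns at 14. Resorcinol 1 is brominated (NBS, MeCN, 0 °C) to 4-bromobenzene-1,3-diol F9. TIPSCl/imidazole silylates the less hindered hydroxyl para to bromine to give 2-bromo-5-[(triisopropylsilyl)oxy]phenol F10. Copper-catalysed propargylation (3-chloro-3-methylbut-1-yne, CuCl2 cat., DBU, MeCN, 0 °C) gives {4-bromo-3-[(2-methylbut-3-yn-2-yl)oxy]phenoxy}triisopropylsilane F11. Heating in N,N-diethylaniline at 150 °C (propargyl Claisen rearrangement, 1,5-hydrogen shift, oxa-6π closure onto the only free ortho carbon) gives 14.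

Step 9. Risks: incomplete or unselective lithiation on an advanced intermediate, butyllithium addition to the chromene, or loss of an aryl silyl ether during methanolysis. The fallback installs the silyl mark on the simple phenol before coupling, sets out from 5 and returns at 19 (it bypasses 16). Phenol 5 is converted with ClC(O)NEt2/NaH into 3-methoxy-5-[(triisopropylsilyl)oxy]phenyl diethylcarbamate F12. Carbamate-directed ortho-metalation between the carbamate and methoxy groups (s-BuLi, TMEDA, THF, −78 °C; Me3SiCl) gives 3-methoxy-5-[(triisopropylsilyl)oxy]-2-(trimethylsilyl)phenyl diethylcarbamate F13. LiAlH4 in THF at 0 °C removes the carbamate to give 3-methoxy-5-[(triisopropylsilyl)oxy]-2-(trimethylsilyl)phenol F14. Mitsunobu reaction with 6 (PPh3, DIAD) gives (R)-triisopropyl{3-methoxy-5-[(oxiran-2-yl)methoxy]-4-(trimethylsilyl)phenoxy}silane F15. Opening of F15 with Grignard reagent 15 (CuI 10 mol %, THF, −30 → 0 °C) gives 19.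

**Further compounds**
F1 | step 10 | 1-methoxy-3-(methoxymethoxy)-5-[(triisopropylsilyl)oxy]benzene | COCOc1cc(OC)cc(O[Si](C(C)C)(C(C)C)C(C)C)c1
F2 | step 10 | 1-{2-methoxy-6-(methoxymethoxy)-4-[(triisopropylsilyl)oxy]phenyl}ethanone | CC(=O)c1c(OC)cc(O[Si](C(C)C)(C(C)C)C(C)C)cc1OCOC
F3 | step 10 | 1-{2-hydroxy-6-methoxy-4-[(triisopropylsilyl)oxy]phenyl}ethanone | CC(=O)c1c(O)cc(O[Si](C(C)C)(C(C)C)C(C)C)cc1OC
F4 | step 10 | (E)-3-(dimethylamino)-1-{2-hydroxy-6-methoxy-4-[(triisopropylsilyl)oxy]phenyl}prop-2-en-1-one | CN(C)/C=C/C(=O)c1c(O)cc(O[Si](C(C)C)(C(C)C)C(C)C)cc1OC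
F5 | step 10 | 3-iodo-5-methoxy-7-[(triisopropylsilyl)oxy]-4H-chromen-4-one | COc1cc(O[Si](C(C)C)(C(C)C)C(C)C)cc2occ(I)c(=O)c12
F6 | step 10 | 2-{2,2-dimethyl-5-[(triisopropylsilyl)oxy]-2H-chromen-8-yl}-4,4,5,5-tetramethyl-1,3,2-dioxaborolane | CC1(C)C=Cc2c(O[Si](C(C)C)(C(C)C)C(C)C)ccc(B3OC(C)(C)C(C)(C)O3)c2O1
F7 | step 10 | 3-{2,2-dimethyl-5-[(triisopropylsilyl)oxy]-2H-chromen-8-yl}-5-methoxy-7-[(triisopropylsilyl)oxy]-4H-chromen-4-one | COc1cc(O[Si](C(C)C)(C(C)C)C(C)C)cc2occ(-c3ccc(O[Si](C(C)C)(C(C)C)C(C)C)c4C=CC(C)(C)Oc34)c(=O)c12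
F8 | step 10 | (3R,4R)-3-{2,2-dimethyl-5-[(triisopropylsilyl)oxy]-2H-chromen-8-yl}-5-methoxy-7-[(triisopropylsilyl)oxy]chroman-4-ol | COc1cc(O[Si](C(C)C)(C(C)C)C(C)C)cc2c1[C@H](O)[C@H](c1ccc(O[Si](C(C)C)(C(C)C)C(C)C)c3c1OC(C)(C)C=C3)CO2
F9 | step 7 | 4-bromobenzene-1,3-diol | Oc1ccc(Br)c(O)c1
F10 | step 7 | 2-bromo-5-[(triisopropylsilyl)oxy]phenol | Oc1cc(O[Si](C(C)C)(C(C)C)C(C)C)ccc1Br
F11 | step 7 | {4-bromo-3-[(2-methylbut-3-yn-2-yl)oxy]phenoxy}triisopropylsilane | C#CC(C)(C)Oc1cc(O[Si](C(C)C)(C(C)C)C(C)C)ccc1Br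
F12 | step 9 | 3-methoxy-5-[(triisopropylsilyl)oxy]phenyl diethylcarbamate | CCN(CC)C(=O)Oc1cc(OC)cc(O[Si](C(C)C)(C(C)C)C(C)C)c1
F13 | step 9 | 3-methoxy-5-[(triisopropylsilyl)oxy]-2-(trimethylsilyl)phenyl diethylcarbamate | CCN(CC)C(=O)Oc1cc(O[Si](C(C)C)(C(C)C)C(C)C)cc(OC)c1[Si](C)(C)C
F14 | step 9 | 3-methoxy-5-[(triisopropylsilyl)oxy]-2-(trimethylsilyl)phenol | COc1cc(O[Si](C(C)C)(C(C)C)C(C)C)cc(O)c1[Si](C)(C)C
F15 | step 9 | (R)-triisopropyl{3-methoxy-5-[(oxiran-2-yl)methoxy]-4-(trimethylsilyl)phenoxy}silane | COc1cc(O[Si](C(C)C)(C(C)C)C(C)C)cc(OC[C@H]2CO2)c1[Si](C)(C)C
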